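**Plan**
- Cuts: first the ether bond between the C4 oxygen of the naphthoate and C2' of the quinone. Then C4–C4a and C1–C8a of ring A. Finally, in the furan so exposed, the ring O–acyl bond, the formyl C–C bond and the prenyl C–C bond, which leads back to dimethyl succinate.
- Enabling feature: benzo ring B (C5–C8) has no substituent and is therefore benzyne. C1(OH), C2(CO2Me), C3(prenyl) and C4(O) of ring A are the four carbons of a 2-siloxyfuran. The furan oxygen ends as the free C1 hydroxyl, and the siloxy oxygen stays masked at C4.
- Forward order: the succinate chain is prenylated, formylated, closed to a furanone and silylated (furan ring). Ring A is then closed onto benzyne, and the ready-made naphthoquinone (rings C and D) is attached last through oxygen.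
- Stereochemistry: the target has no stereocentre and no E/Z alkene. The stereocentres of the intermediates are racemic and disappear on aromatisation.

Key step: step 6

Remark: locants C1–C8a refer to the naphthoate half of the target and prenyl means 3-methylbut-2-en-1-yl. The 2(3H)- and 2(5H)-furanone tautomers are treated as equivalent entries to the siloxyfuran, because silylation of either gives the same compound.

Step 1
Reactants: 1 dimethyl succinate; 2 prenyl bromide
Product: 4 dimethyl 2-(3-methylbut-2-enyl)succinate (racemic), via lithium enolate of dimethyl succinate 3 (not isolated)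
Conditions: LiN(i-Pr)2 (1.05 equiv), THF, –78 °C; then 2, DMPU, –78 → 0 °C
Reagents that add atoms: none
Why: Kinetic ester-enolate alkylation (SN2 at the primary allylic carbon of 2), in which the mono-enolate 3 is fully formed at –78 °C before Claisen self-condensation can start, and the new stereocentre arises racemic, which does not matter because it becomes an sp2 furan carbon in step 4.

Step 2
Reactants: 4 dimethyl 2-(3-methylbut-2-enyl)succinate
Product: 6 dimethyl 2-formyl-3-(3-methylbut-2-enyl)succinate (racemic; aldehyde–enol tautomers), via sodium enolate of the formyl diester 5 (not isolated)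
Conditions: NaH, HCO2Me (excess), MeOH (cat.), THF, 0 °C → rt; then 1 M HCl, 0 °C
Reagents that add atoms: methyl formate, COC=O
Why: Crossed Claisen condensation (formylation) under thermodynamic control, classical for 2-alkylsuccinates, in which only acylation of the free methylene leaves an acidic proton so that the reversible process drains into the stabilised enolate 5, and the formyl-bearing stereocentre is labile through its enol and needs no control.

Step 3
Reactants: 6 dimethyl 2-formyl-3-(3-methylbut-2-enyl)succinate
Product: 7 methyl 4-(3-methylbut-2-enyl)-5-oxo-4,5-dihydrofuran-3-carboxylate (racemic)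
Conditions: CSA (10 mol %), toluene, reflux, 4 Å molecular sieves in a Soxhlet head (removal of MeOH)
Reagents that add atoms: none
Why: Acid-catalysed enol lactonisation (intramolecular transesterification, 5-exo-trig at the distal ester carbonyl), known for formylsuccinic esters, which should work because the β-formyl ester is largely enolised, the sieves take up methanol and pull the equilibrium over, an isolated trisubstituted alkene tolerates catalytic sulfonic acid in hot anhydrous toluene, and drift to the conjugated 2(5H)-tautomer is harmless.

Step 4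
Reactants: 7 methyl 4-(3-methylbut-2-enyl)-5-oxo-4,5-dihydrofuran-3-carboxylate
Product: 8 methyl 4-(3-methylbut-2-enyl)-5-(triisopropylsilyloxy)furan-3-carboxylate
Conditions: TIPSOTf, Et3N, CH2Cl2, 0 °C
Reagents that add atoms: triisopropylsilyl triflate, CC(C)[Si](OS(=O)(=O)C(F)(F)F)(C(C)C)C(C)C
Why: Soft enolisation and O-silylation of a butenolide, the standard entry to 2-siloxyfurans, in which the C4 proton (α to the lactone carbonyl and allylic) is removed with gain of furan aromaticity, the hard silyl triflate binds at oxygen, and the racemic stereocentre is erased.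

Step 5
Reactants: 9 2-iodophenol
Product: 10 2-iodophenyl trifluoromethanesulfonate
Conditions: Tf2O, pyridine, CH2Cl2, 0 °C → rt
Reagents that add atoms: triflic anhydride, O=S(=O)(OS(=O)(=O)C(F)(F)F)C(F)(F)F
Why: Routine O-sulfonylation of a phenol, to which the aryl iodide is inert.

Step 6
Reactants: 8 methyl 4-(3-methylbut-2-enyl)-5-(triisopropylsilyloxy)furan-3-carboxylate; 10 2-iodophenyl trifluoromethanesulfonate
Product: 14 methyl 1-hydroxy-3-(3-methylbut-2-enyl)-4-(triisopropylsilyloxy)-2-naphthoate, via 2-(triflyloxy)phenylmagnesium chloride 11 (not isolated), via benzyne 12 (not isolated), via oxygen-bridged cycloadduct 13 (not isolated)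
Conditions: 8 (1 equiv), 10 (1.3 equiv), Me3SiCH2MgCl (1.4 equiv, slow addition), THF, –78 °C → rt; aq. NH4Cl; then PPTS (cat.), CH2Cl2, rt
Reagents that add atoms: none
Why: Iodine–magnesium exchange of 10 with the weakly basic, weakly nucleophilic Me3SiCH2MgCl gives 11, which expels Mg(OTf)Cl and releases benzyne 12 without fluoride, so the ester and the silyl ketene acetal unit of 8 are not touched. Benzyne adds suprafacially across furan C2 and C5 in a concerted, possibly asynchronous [4+2] cycloaddition that forms C1–C8a and C4–C4a at once and so closes ring A as the six-membered carbocycle of the oxygen-bridged adduct 13. In 13 the C4 bridgehead is a silyl ketal: with the magnesium salt held between bridge oxygen and ester carbonyl, or with the mild acid of the work-up, the siloxy lone pair expels the bridge oxygen from C4, and the arenium-like cation loses the C1 proton faster than the hindered TIPS group can be transferred, which leaves OH at C1 and OTIPS at C4 in 14. The closest known reaction type is the aryne Diels–Alder reaction of 2-alkoxy- and 2-siloxyfurans with opening of the adduct to 4-oxygenated 1-naphthols. The two bridgehead stereocentres of 13 are fixed relative to each other by the bridge, arise racemic and vanish on aromatisation, and the symmetry of benzyne leaves no regiochemical question. The selectivity needed is furan diene over prenyl alkene (ene or [2+2] reaction), and it is secured by the s-cis-locked, donor-raised diene of the siloxyfuran, which should outrun an isolated trisubstituted alkene.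

Step 7
Reactants: 14 methyl 1-hydroxy-3-(3-methylbut-2-enyl)-4-(triisopropylsilyloxy)-2-naphthoate; 15 2-bromo-1,4-naphthoquinone
Product: 17 rubioncolin C, via caesium C4-naphtholate 16 (not isolated)
Conditions: 15 (1.1 equiv), CsF (2.5 equiv, dried), degassed DMF, Ar, 0 °C → rt
Reagents that add atoms: none
Why: Fluoride-triggered desilylation followed by conjugate addition–elimination on a haloquinone, the standard route to 2-aryloxy-1,4-naphthoquinones, in which only the C4 oxide is unmasked and reactive (the C1 hydroxyl is tied up in a hydrogen bond to the ester), C-attack is blocked because both ortho and para positions are substituted, and ipso and cine pathways give the same product since the benzo ring of 15 is unsubstituted.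

**Compound list**
1 | dimethyl succinate | COC(=O)CCC(=O)OC | starting material
2 | prenyl bromide (1-bromo-3-methylbut-2-ene) | CC(C)=CCBr | starting material
3 | lithium enolate of dimethyl succinate | COC(=O)CC=C([O-])OC.[Li+] | intermediate (not isolated)
4 | dimethyl 2-(3-methylbut-2-enyl)succinate, racemic | COC(=O)CC(CC=C(C)C)C(=O)OC | intermediate
5 | sodium enolate of dimethyl 2-formyl-3-(3-methylbut-2-enyl)succinate, racemic, enolate geometry mobile | COC(=O)C(=C[O-])C(CC=C(C)C)C(=O)OC.[Na+] | intermediate (not isolated)
6 | dimethyl 2-formyl-3-(3-methylbut-2-enyl)succinate, racemic, drawn as the aldehyde, in equilibrium with its enol | COC(=O)C(C=O)C(CC=C(C)C)C(=O)OC | intermediate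
7 | methyl 4-(3-methylbut-2-enyl)-5-oxo-4,5-dihydrofuran-3-carboxylate, racemic | COC(=O)C1=COC(=O)C1CC=C(C)C | intermediate
8 | methyl 4-(3-methylbut-2-enyl)-5-(triisopropylsilyloxy)furan-3-carboxylate | COC(=O)c1coc(O[Si](C(C)C)(C(C)C)C(C)C)c1CC=C(C)C | intermediate
9 | 2-iodophenol | Oc1ccccc1I | starting material
10 | 2-iodophenyl trifluoromethanesulfonate | O=S(=O)(Oc1ccccc1I)C(F)(F)F | intermediate
11 | 2-(triflyloxy)phenylmagnesium chloride | O=S(=O)(Oc1ccccc1[Mg]Cl)C(F)(F)F | intermediate (not isolated)
12 | benzyne | C1#CC=CC=C1 | intermediate (not isolated)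
13 | methyl 1,4-epoxy-3-(3-methylbut-2-enyl)-4-(triisopropylsilyloxy)-1,4-dihydronaphthalene-2-carboxylate, racemic, one enantiomer drawn | COC(=O)C1=C(CC=C(C)C)[C@]2(O[Si](C(C)C)(C(C)C)C(C)C)O[C@H]1c1ccccc12 | intermediate (not isolated)
14 | methyl 1-hydroxy-3-(3-methylbut-2-enyl)-4-(triisopropylsilyloxy)-2-naphthoate | COC(=O)c1c(CC=C(C)C)c(O[Si](C(C)C)(C(C)C)C(C)C)c2ccccc2c1O | intermediate
15 | 2-bromo-1,4-naphthoquinone | O=C1C=C(Br)C(=O)c2ccccc12 | starting material
16 | caesium 4-hydroxy-3-(methoxycarbonyl)-2-(3-methylbut-2-enyl)naphthalen-1-olate | COC(=O)c1c(CC=C(C)C)c([O-])c2ccccc2c1O.[Cs+] | intermediate (not isolated)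
17 | rubioncolin C | COC(=O)c1c(CC=C(C)C)c(OC2=CC(=O)c3ccccc3C2=O)c2ccccc2c1O | target

**Count**
Total steps: 7. Longest linear sequence: 6 (steps 1, 2, 3, 4, 6, 7). Step 5 is a one-step side branch.

**Steps most likely to fail**

Step 3 (enol lactonisation).
- What may go wrong: acyl transfer to the enol oxygen is reversible and may stall through re-addition of methanol. Dehydrative aromatisation with retention of the methoxy group, or protonation of the prenyl alkene, may compete.
- Fallback, from 2 back to 8: the lactone ring is closed by olefination instead of acyl transfer, and no acid is used. Prenyl bromide 2 alkylates the sodium salt of triethyl phosphonoacetate (NaH, THF, 0 °C) to give ethyl 2-(diethoxyphosphoryl)-5-methylhex-4-enoate F1. Saponification (NaOH, aqueous EtOH, then HCl) gives 2-(diethoxyphosphoryl)-5-methylhex-4-enoic acid F2. O-Alkylation of its carboxylate with methyl bromopyruvate (Et3N, acetone, 0 °C) gives 3-methoxy-2,3-dioxopropyl 2-(diethoxyphosphoryl)-5-methylhex-4-enoate F3. An intramolecular Horner–Wadsworth–Emmons reaction (LiCl, DBU, MeCN) then closes methyl 4-(3-methylbut-2-enyl)-5-oxo-2,5-dihydrofuran-3-carboxylate F4, the conjugated tautomer of 7. TIPSOTf and Et3N, as in step 4, convert it into 8.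

Step 6 (aryne cycloaddition and opening).
- What may go wrong: benzyne may be diverted into an ene or [2+2] reaction at the electron-rich trisubstituted alkene while the diene terminus is crowded by the TIPS and prenyl groups. Premature opening of the adduct in the flask may be followed by further arylation.
- Fallback, from 1 back to 14: a less reactive terminal alkene is carried through the cycloaddition, and the prenyl terminus is built afterwards.
- Enolate 3, made from 1, is alkylated with allyl bromide to give dimethyl 2-allylsuccinate F5. Formylation as in step 2 passes through the sodium enolate of the allyl formyl diester F6 to dimethyl 2-allyl-3-formylsuccinate F7. Lactonisation as in step 3 gives methyl 4-allyl-5-oxo-4,5-dihydrofuran-3-carboxylate F8, and silylation as in step 4 gives methyl 4-allyl-5-(triisopropylsilyloxy)furan-3-carboxylate F9.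
- Reaction with 10 and Me3SiCH2MgCl as in step 6 gives methyl 3-allyl-1,4-epoxy-4-(triisopropylsilyloxy)-1,4-dihydronaphthalene-2-carboxylate F10. This opens to methyl 3-allyl-1-hydroxy-4-(triisopropylsilyloxy)-2-naphthoate F11. Cross metathesis with 2-methyl-2-butene (second-generation Grubbs catalyst, CH2Cl2, 40 °C) then gives 14.

Step 7 (desilylative etherification).
- What may go wrong: electron transfer from the liberated hydroquinone mono-anion to the bromoquinone (redox exchange), followed by base-induced tautomerisation of the oxidised partner, may drain the nucleophile before C–O bond formation.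
- Fallback, from 14 back to 17: the C1 hydroxyl is capped first, so that the oxide released by fluoride is no longer part of a hydroquinone. MOMCl and NaH (THF–DMF, 0 °C) give methyl 1-(methoxymethoxy)-3-(3-methylbut-2-enyl)-4-(triisopropylsilyloxy)-2-naphthoate F12. CsF in degassed DMF releases caesium 4-(methoxymethoxy)-3-(methoxycarbonyl)-2-(3-methylbut-2-enyl)naphthalen-1-olate F13, which substitutes the bromide of 15 to give rubioncolin C 1-O-methoxymethyl ether F14. Dilute TFA in wet CH2Cl2 at 0 °C removes the acetal, which is activated by the neighbouring ester, and gives 17.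

**Further compounds**
F1 | step 3 | ethyl 2-(diethoxyphosphoryl)-5-methylhex-4-enoate, racemic | CCOC(=O)C(CC=C(C)C)P(=O)(OCC)OCC
F2 | step 3 | 2-(diethoxyphosphoryl)-5-methylhex-4-enoic acid, racemic | OC(=O)C(CC=C(C)C)P(=O)(OCC)OCC
F3 | step 3 | 3-methoxy-2,3-dioxopropyl 2-(diethoxyphosphoryl)-5-methylhex-4-enoate, racemic | COC(=O)C(=O)COC(=O)C(CC=C(C)C)P(=O)(OCC)OCC
F4 | step 3 | methyl 4-(3-methylbut-2-enyl)-5-oxo-2,5-dihydrofuran-3-carboxylate | COC(=O)C1=C(CC=C(C)C)C(=O)OC1
F5 | step 6 | dimethyl 2-allylsuccinate, racemic | COC(=O)CC(CC=C)C(=O)OC
F6 | step 6 | sodium enolate of dimethyl 2-allyl-3-formylsuccinate, racemic | COC(=O)C(=C[O-])C(CC=C)C(=O)OC.[Na+]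
F7 | step 6 | dimethyl 2-allyl-3-formylsuccinate, racemic, aldehyde–enol tautomers | COC(=O)C(C=O)C(CC=C)C(=O)OC
F8 | step 6 | methyl 4-allyl-5-oxo-4,5-dihydrofuran-3-carboxylate, racemic | COC(=O)C1=COC(=O)C1CC=C
F9 | step 6 | methyl 4-allyl-5-(triisopropylsilyloxy)furan-3-carboxylate | COC(=O)c1coc(O[Si](C(C)C)(C(C)C)C(C)C)c1CC=C
F10 | step 6 | methyl 3-allyl-1,4-epoxy-4-(triisopropylsilyloxy)-1,4-dihydronaphthalene-2-carboxylate, racemic, one enantiomer drawn | COC(=O)C1=C(CC=C)[C@]2(O[Si](C(C)C)(C(C)C)C(C)C)O[C@H]1c1ccccc12
F11 | step 6 | methyl 3-allyl-1-hydroxy-4-(triisopropylsilyloxy)-2-naphthoate | COC(=O)c1c(CC=C)c(O[Si](C(C)C)(C(C)C)C(C)C)c2ccccc2c1O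
F12 | step 7 | methyl 1-(methoxymethoxy)-3-(3-methylbut-2-enyl)-4-(triisopropylsilyloxy)-2-naphthoate | COCOc1c(C(=O)OC)c(CC=C(C)C)c(O[Si](C(C)C)(C(C)C)C(C)C)c2ccccc12
F13 | step 7 | caesium 4-(methoxymethoxy)-3-(methoxycarbonyl)-2-(3-methylbut-2-enyl)naphthalen-1-olate | COCOc1c(C(=O)OC)c(CC=C(C)C)c([O-])c2ccccc12.[Cs+]
F14 | step 7 | rubioncolin C 1-O-methoxymethyl ether | COCOc1c(C(=O)OC)c(CC=C(C)C)c(OC2=CC(=O)c3ccccc3C2=O)c2ccccc12
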